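**Retrosynthetic overview**
- Target ⇐ acid-mediated desilylation, dehydration and acetal hydrolysis of a 3-silyloxy-indanone diethyl acetal, telescoped with the ring-forming event.
- Benzene ring and five-membered ketone ring, formed together in the last step ⇐ rhodium-catalysed [2+2+2] of acetylene with a 1,6-diyne whose three-atom tether (C=O, CH–azulenyl, C(Me)–OSiMe3) becomes C1–C2–C3 of the indenone.
- Diyne ⇐ aldol union of an azulenylmethyl propynyl ketone with 5,5-diethoxypent-3-yn-2-one.
- Azulenyl ynone ⇐ guaiazulene + ethyl diazoacetate (C–H alkylation), then propynyl addition; ynone acetal ⇐ 3,3-diethoxyprop-1-yne + acetic anhydride.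
- Ring order: the azulene is bought intact as guaiazulene; the two indenone rings are made last, in one operation.

Assumption: the target has no stereocentre and no defined axis, so the achiral structure as drawn is the compound to be made; the two stereocentres created in the aldol step form unselectively and are destroyed in the last step.

Abbreviation: Az = 3,8-dimethyl-5-(propan-2-yl)azulen-1-yl (the guaiazulen-3-yl group).

**Step 1**
Reactants: 1 guaiazulene; 2 ethyl diazoacetate
Product: 3 ethyl 2-Az-acetate
Conditions: AgOSO2CF3 (5 mol %), CH2Cl2, 25 °C, slow addition of 2 (1.2 equiv)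
Reagents that add atoms: none
Why: The electrophilic silver carbene from 2 is attacked by the only free, most nucleophilic five-ring carbon of guaiazulene (C3) and proton transfer completes a formal C–H insertion (metal-carbene C–H alkylation of an azulene), slow addition keeping carbene dimerisation down.

**Step 2**
Reactants: 3 ethyl 2-Az-acetate; 4 propyne
Product: 6 1-Az-pent-3-yn-2-one, via 1-propynyllithium 5 (not isolated)
Conditions: 4, n-BuLi, THF, −78 °C; BF3·OEt2; then 3, −78 °C; H2O
Reagents that add atoms: none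
Why: Yamaguchi–Hirao ester alkynylation, in which the boron-bound tetrahedral adduct persists at −78 °C and releases the ynone only on quench, so over-addition and enolisation of the acidic CH2 are avoided.

**Step 3**
Reactants: 7 3,3-diethoxyprop-1-yne; 8 acetic anhydride
Product: 10 5,5-diethoxypent-3-yn-2-one, via lithium acetylide 9 (not isolated)
Conditions: n-BuLi, THF, −78 °C; then cannulated into Ac2O (3 equiv), THF, −78 °C
Reagents that add atoms: none
Why: Acylation of a lithium acetylide by inverse addition into excess anhydride stops at the ynone because the acetylide never meets free product.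

**Step 4**
Reactants: 6 1-Az-pent-3-yn-2-one; 10 5,5-diethoxypent-3-yn-2-one
Product: 13 9,9-diethoxy-6-methyl-5-Az-6-[(trimethylsilyl)oxy]nona-2,7-diyn-4-one (diastereomer mixture), via lithium enolate 11 (not isolated), via lithium aldolate 12 (not isolated)
Conditions: LiN(SiMe3)2, THF, −78 °C; 10, −78 °C; Me3SiCl, −78 → 0 °C
Reagents that add atoms: chlorotrimethylsilane, C[Si](C)(C)Cl
Why: Kinetic lithium-enolate aldol addition of the CH2 flanked by azulene and ynone carbonyl to the unhindered methyl ynone 10 (1,2-addition at −78 °C), with O-silylation of the aldolate blocking retro-aldol and oxa-Michael closure, the two new stereocentres being formed as a mixture that is erased in step 5.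

**Step 5**
Reactants: 13 silyloxy diyne; 14 acetylene
Product: 16 2-Az-3,7-dimethyl-1-oxo-1H-indene-4-carbaldehyde (target), via silyloxyindanone acetal 15 (not isolated)
Conditions: [Rh(cod)2]BF4 (5 mol %), rac-BINAP (5 mol %), acetylene (1 atm), CH2Cl2, 25 °C; then p-TsOH·H2O, acetone/H2O (10:1), 45 °C
Reagents that add atoms: water, O
Why: Rhodium-catalysed [2+2+2] alkyne cyclotrimerisation, in which oxidative coupling of the two tethered alkynes on monovalent rhodium gives a rhodacyclopentadiene that inserts acetylene and reductively eliminates to close the benzene ring and the five-membered ring together with regiochemistry fixed by the tether, after which acid removes the silyl ether, dehydrates the tertiary β-hydroxy ketone (E1/E1cB) to the indenone and hydrolyses the acetal, leaving no stereocentre.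

**Compound list**
1 | guaiazulene (1,4-dimethyl-7-(propan-2-yl)azulene) | c1cc(C)c2cc(C(C)C)ccc(C)c1-2 | starting material
2 | ethyl diazoacetate | CCOC(=O)C=[N+]=[N-] | starting material
3 | ethyl 2-[3,8-dimethyl-5-(propan-2-yl)azulen-1-yl]acetate | CCOC(=O)Cc1cc(C)c2cc(C(C)C)ccc(C)c1-2 | intermediate
4 | propyne | CC#C | starting material
5 | 1-propynyllithium | [Li]C#CC | intermediate
6 | 1-[3,8-dimethyl-5-(propan-2-yl)azulen-1-yl]pent-3-yn-2-one | CC#CC(=O)Cc1cc(C)c2cc(C(C)C)ccc(C)c1-2 | intermediate
7 | 3,3-diethoxyprop-1-yne | C#CC(OCC)OCC | starting material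
8 | acetic anhydride | CC(=O)OC(C)=O | starting material
9 | (3,3-diethoxyprop-1-yn-1-yl)lithium | [Li]C#CC(OCC)OCC | intermediate
10 | 5,5-diethoxypent-3-yn-2-one | CC(=O)C#CC(OCC)OCC | intermediate
11 | lithium (Z)-enolate of 6 (O-lithio 1-Az-pent-1-en-3-yn-2-olate) | CC#C/C(O[Li])=C/c1cc(C)c2cc(C(C)C)ccc(C)c1-2 | intermediate
12 | lithium aldolate (lithium alkoxide of 9,9-diethoxy-6-hydroxy-6-methyl-5-Az-nona-2,7-diyn-4-one; diastereomer mixture) | CC#CC(=O)C(c1cc(C)c2cc(C(C)C)ccc(C)c1-2)C(C)(O[Li])C#CC(OCC)OCC | intermediate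
13 | 9,9-diethoxy-5-[3,8-dimethyl-5-(propan-2-yl)azulen-1-yl]-6-methyl-6-[(trimethylsilyl)oxy]nona-2,7-diyn-4-one (racemic diastereomer mixture) | CC#CC(=O)C(c1cc(C)c2cc(C(C)C)ccc(C)c1-2)C(C)(O[Si](C)(C)C)C#CC(OCC)OCC | intermediate
14 | acetylene (ethyne) | C#C | starting material
15 | 4-(diethoxymethyl)-2-[3,8-dimethyl-5-(propan-2-yl)azulen-1-yl]-3,7-dimethyl-3-[(trimethylsilyl)oxy]-2,3-dihydro-1H-inden-1-one (racemic diastereomer mixture) | CC1(O[Si](C)(C)C)C(c2cc(C)c3cc(C(C)C)ccc(C)c2-3)C(=O)c2c(C)ccc(C(OCC)OCC)c21 | intermediate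
16 | 2-[3,8-dimethyl-5-(propan-2-yl)azulen-1-yl]-3,7-dimethyl-1-oxo-1H-indene-4-carbaldehyde (achiral) | CC1=C(c2cc(C)c3cc(C(C)C)ccc(C)c2-3)C(=O)c2c(C)ccc(C=O)c21 | target

**Step count**
Total step count: 5.
Longest linear sequence: 4 steps (steps 1, 2, 4, 5); step 3 is a one-step side branch.

**Three steps most likely to fail**

Step 5 (key cyclotrimerisation). The azulene may bind the cationic rhodium, acetylene may oligomerise, and the doubly internal diyne may react slowly. The fallback sets out from 13 and comes back to the route at 16. Liquid ethynyltrimethylsilane, used in measured excess, replaces acetylene gas in the same rhodium-catalysed cycloaddition, so that silicon acts as a traceless blocking group on a more reactive terminal alkyne. This gives 4-(diethoxymethyl)-2-Az-3,7-dimethyl-5-(trimethylsilyl)-3-[(trimethylsilyl)oxy]indan-1-one F1 and its regioisomer 4-(diethoxymethyl)-2-Az-3,7-dimethyl-6-(trimethylsilyl)-3-[(trimethylsilyl)oxy]indan-1-one F2, which need not be separated. n-Bu4NF in wet THF at 60 °C then strips the aryl and O-silyl groups with E1cB loss of the tertiary oxygen, and aqueous HCl cleaves the acetal to give 16.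

Step 4 (aldol of a stabilised ynone enolate with a ynone). Conjugate addition, retro-aldol or self-condensation of 6 may compete. The fallback sets out from 3 (with 10) and comes back at 13; it reorders the bond construction so that a harder amide enolate does the aldol and the propynyl ketone is installed last. Ester 3 is converted with MeNH(OMe)·HCl and i-PrMgCl (THF, −20 °C) into N-methoxy-N-methyl-2-Az-acetamide F3. Its enolate (LiN(i-Pr)2, THF, −78 °C) is added to 10 and trapped with Me3SiCl to give 6,6-diethoxy-N-methoxy-N,3-dimethyl-2-Az-3-[(trimethylsilyl)oxy]hex-4-ynamide F4. Chelation-controlled mono-addition of CH3C≡CMgBr (THF, 0 → 25 °C) then gives 13.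

Step 1 (carbene C–H alkylation). Cyclopropanation or ring expansion of the azulene, double alkylation, or silver-induced oxidation of guaiazulene may lower the yield. The fallback sets out from 1 and comes back at 3; it replaces carbene chemistry with a Friedel–Crafts hydroxyalkylation and ionic reduction. Guaiazulene reacts with ethyl glyoxylate (CH2Cl2, 25 °C) at C3 to give ethyl 2-hydroxy-2-Az-acetate F5. Et3SiH with CF3CO2H (CH2Cl2, 0 °C) reduces the azulene-stabilised cation to 3.

**Further compounds**
F1 | step 5 | 4-(diethoxymethyl)-2-[3,8-dimethyl-5-(propan-2-yl)azulen-1-yl]-3,7-dimethyl-5-(trimethylsilyl)-3-[(trimethylsilyl)oxy]-2,3-dihydro-1H-inden-1-one | CC1(O[Si](C)(C)C)C(c2cc(C)c3cc(C(C)C)ccc(C)c2-3)C(=O)c2c(C)cc([Si](C)(C)C)c(C(OCC)OCC)c21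
F2 | step 5 | 4-(diethoxymethyl)-2-[3,8-dimethyl-5-(propan-2-yl)azulen-1-yl]-3,7-dimethyl-6-(trimethylsilyl)-3-[(trimethylsilyl)oxy]-2,3-dihydro-1H-inden-1-one | CC1(O[Si](C)(C)C)C(c2cc(C)c3cc(C(C)C)ccc(C)c2-3)C(=O)c2c(C)c([Si](C)(C)C)cc(C(OCC)OCC)c21
F3 | step 4 | 2-[3,8-dimethyl-5-(propan-2-yl)azulen-1-yl]-N-methoxy-N-methylacetamide | CON(C)C(=O)Cc1cc(C)c2cc(C(C)C)ccc(C)c1-2
F4 | step 4 | 2-[3,8-dimethyl-5-(propan-2-yl)azulen-1-yl]-6,6-diethoxy-N-methoxy-N,3-dimethyl-3-[(trimethylsilyl)oxy]hex-4-ynamide (diastereomer mixture) | CON(C)C(=O)C(c1cc(C)c2cc(C(C)C)ccc(C)c1-2)C(C)(O[Si](C)(C)C)C#CC(OCC)OCC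
F5 | step 1 | ethyl 2-[3,8-dimethyl-5-(propan-2-yl)azulen-1-yl]-2-hydroxyacetate (racemic) | CCOC(=O)C(O)c1cc(C)c2cc(C(C)C)ccc(C)c1-2
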